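**Retrosynthetic overview**

1. The route rests on C3 of the 2,3-dihydrobenzofuran: a benzylic carbinol carbon bonded to C3a, which sits ortho to the O1-bearing C7a. An aryl metal at C3a can therefore reach an aldehyde carbon (the future C3) that the O1–C2 ether holds in place, and this closes the dihydrofuran ring, the only ring that is built (the benzene ring is bought).
2. Target 19 ⇐ allylic PMB ether 17 (DDQ, then MnO2) ⇐ (R)-carbinol 14 + angelic acid 15 ⇐ methyl ketone 13 (asymmetric transfer hydrogenation) ⇐ C3 acetylation of 12.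
3. 12 ⇐ Nozaki–Hiyama–Kishi closure of the C3–C3a bond in the iodoaryl ether aldehyde 10; the C2 centre directs C3.
4. 10 ⇐ glycol cleavage of diol 9 ⇐ acetonide 8 ⇐ SNAr of the anti alcohol 5 on 4'-fluoro-3'-iodoacetophenone 7.
5. 5 ⇐ Felkin–Anh addition of the 2-lithioallyl PMB ether 4 to (S)-glyceraldehyde acetonide 3, whose own stereocentre is later cut out.

Key step: step 7

Remark: benzofuran numbering (O1, C2, C3, C3a, C4 to C7, C7a) is used; the anti adduct 5 is assumed to be separable from its syn epimer by chromatography on silica.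

**Route**

Step 1
Reactants: 1 2-bromoprop-2-en-1-ol
Product: 2 2-bromo-3-(4-methoxybenzyloxy)prop-1-ene
Conditions: NaH, n-Bu4NI (cat.), THF/DMF, 0 °C → rt
Reagents that add atoms: 4-methoxybenzyl chloride, COc1ccc(CCl)cc1
Why: Williamson etherification, in which the sodium alkoxide of 1 displaces chloride from the benzylic chloride under iodide catalysis while the vinyl bromide is inert to NaH at this temperature; no stereocentre is formed.

Step 2
Reactants: 2 2-bromo-3-(4-methoxybenzyloxy)prop-1-ene; 3 (S)-2,2-dimethyl-1,3-dioxolane-4-carbaldehyde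
Product: 5 (R)-1-[(S)-2,2-dimethyl-1,3-dioxolan-4-yl]-2-[(4-methoxybenzyloxy)methyl]prop-2-en-1-ol, via 2-lithioallyl PMB ether 4 (not isolated)
Conditions: t-BuLi (2.05 equiv), Et2O, −78 °C; then freshly distilled 3, −78 °C; H2O quench; SiO2 separation of the anti adduct
Reagents that add atoms: none
Why: Bromine–lithium exchange gives the 2-lithioallyl ether 4, which adds to the α-alkoxy aldehyde in the Felkin–Anh sense (attack anti to the dioxolane C–O bond), so the anti adduct with the (R)-carbinol centre should be the major, separable diastereomer.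

Step 3
Reactants: 6 4'-fluoroacetophenone
Product: 7 4'-fluoro-3'-iodoacetophenone
Conditions: NIS, CF3SO3H, 0 °C → rt
Reagents that add atoms: N-iodosuccinimide, O=C1CCC(=O)N1I
Why: Electrophilic aromatic iodination with NIS activated by triflic acid, in which fluorine directs ortho and the protonated acetyl group directs meta, both to C3', and the strongly acidic medium holds back enol iodination of the methyl ketone.

Step 4
Reactants: 5 (R)-1-[(S)-2,2-dimethyl-1,3-dioxolan-4-yl]-2-[(4-methoxybenzyloxy)methyl]prop-2-en-1-ol; 7 4'-fluoro-3'-iodoacetophenone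
Product: 8 1-[4-({(R)-1-[(S)-2,2-dimethyl-1,3-dioxolan-4-yl]-2-[(4-methoxybenzyloxy)methyl]prop-2-en-1-yl}oxy)-3-iodophenyl]ethan-1-one
Conditions: KN(SiMe3)2 (1.0 equiv), THF, −20 °C; then 7, DMF, −20 °C → rt
Reagents that add atoms: none
Why: Nucleophilic aromatic substitution by addition–elimination, in which the potassium alkoxide of 5 attacks the fluorine-bearing carbon para to the acetyl group and fluoride leaves, so the C–O bond of the carbinol is never broken and its (R) configuration is retained.

Step 5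
Reactants: 8 the acetonide aryl ether from step 4
Product: 9 1-[4-({(2S,3R)-1,2-dihydroxy-4-[(4-methoxybenzyloxy)methyl]pent-4-en-3-yl}oxy)-3-iodophenyl]ethan-1-one
Conditions: AcOH/H2O (4:1), 40 °C
Reagents that add atoms: none
Why: Acid-catalysed hydrolysis of the terminal isopropylidene acetal, to which the PMB ether, the allylic aryl ether and the aryl iodide are stable, with no stereocentre affected.

Step 6
Reactants: 9 the 1,2-diol from step 5
Product: 10 (R)-2-(4-acetyl-2-iodophenoxy)-3-[(4-methoxybenzyloxy)methyl]but-3-enal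
Conditions: NaIO4 on SiO2, CH2Cl2, 0 °C → rt; filtered, concentrated cold and used at once
Reagents that add atoms: none
Why: Periodate glycol cleavage (Malaprade reaction) under neutral conditions turns the secondary carbinol carbon into the aldehyde and leaves the neighbouring aryloxy-bearing centre, with its acidic allylic α-hydrogen, unchanged.

Step 7
Reactants: 10 (R)-2-(4-acetyl-2-iodophenoxy)-3-[(4-methoxybenzyloxy)methyl]but-3-enal
Product: 12 1-{(2R,3S)-3-hydroxy-2-[3-(4-methoxybenzyloxy)prop-1-en-2-yl]-2,3-dihydrobenzofuran-5-yl}ethan-1-one (trans), via arylchromium dichloride 11 (not isolated)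
Conditions: CrCl2 (6 equiv), NiCl2 (1 mol%), degassed DMF, rt, 0.02 M; then H2O
Reagents that add atoms: none
Why: CrCl2 reduces NiCl2 to zerovalent nickel, which undergoes oxidative addition to the aryl C–I bond, and aryl transfer from nickel to trivalent chromium gives arylchromium dichloride 11, which adds to the aldehyde carbonyl. The closest known reaction type is the intramolecular Nozaki–Hiyama–Kishi coupling of aryl and alkenyl iodides with aldehydes. The dihydrofuran ring closes in a 5-exo-trig mode on the C=O group and the C3–C3a bond is formed. The new centre C3 is controlled by the existing C2 centre: the aldehyde should react through the rotamer whose oxygen, carrying the solvated chromium, lies opposite the C2 alkenyl substituent, so the trans (2R,3S) alcohol is expected. The step needs addition to the aldehyde and not to the C5 methyl ketone, which the low reactivity of arylchromium reagents toward ketones secures, and it needs C2 to keep its configuration, which the neutral, non-basic medium secures. The nickel loading is kept low so that transfer to chromium outruns insertion of the arylnickel into the 1,1-disubstituted alkene.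

Step 8
Reactants: 12 the trans carbinol from step 7
Product: 13 (2R,3S)-5-acetyl-2-[3-(4-methoxybenzyloxy)prop-1-en-2-yl]-2,3-dihydrobenzofuran-3-yl acetate
Conditions: Ac2O, pyridine, DMAP (cat.), CH2Cl2, 0 °C
Reagents that add atoms: acetic anhydride, CC(=O)OC(C)=O
Why: DMAP-catalysed acylation of the secondary benzylic alcohol, in which the C3–O bond is not broken and the configuration is retained.

Step 9
Reactants: 13 the keto acetate from step 8
Product: 14 (2R,3S)-5-[(R)-1-hydroxyethyl]-2-[3-(4-methoxybenzyloxy)prop-1-en-2-yl]-2,3-dihydrobenzofuran-3-yl acetate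
Conditions: RuCl[(R,R)-TsDPEN](p-cymene) (2 mol%), HCO2H/Et3N (5:2), EtOAc, 30 °C
Reagents that add atoms: none
Why: Noyori asymmetric transfer hydrogenation, in which the (R,R)-configured ruthenium hydride delivers hydride to one face of the aryl methyl ketone through the outer-sphere six-membered transition state, sets the (R)-carbinol under catalyst control, and leaves the acetate, the isolated alkene and the PMB ether alone.

Step 10
Reactants: 14 the (R)-carbinol from step 9; 15 angelic acid
Product: 17 (R)-1-{(2R,3S)-3-acetoxy-2-[3-(4-methoxybenzyloxy)prop-1-en-2-yl]-2,3-dihydrobenzofuran-5-yl}ethyl (Z)-2-methylbut-2-enoate, via angelic 2,4,6-trichlorobenzoic anhydride 16 (not isolated)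
Conditions: 15, 2,4,6-Cl3C6H2COCl, Et3N, toluene, rt; then 14, 75 °C, no DMAP
Reagents that add atoms: none
Why: Yamaguchi esterification, in which the alcohol attacks the less hindered angeloyl carbonyl of the mixed anhydride, while leaving out DMAP avoids the conjugate addition–elimination that would turn the (Z)-alkene into the tiglate; the carbinol configuration is retained.

Step 11
Reactants: 17 the PMB-protected diester from step 10
Product: 18 (R)-1-[(2R,3S)-3-acetoxy-2-(3-hydroxyprop-1-en-2-yl)-2,3-dihydrobenzofuran-5-yl]ethyl (Z)-2-methylbut-2-enoate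
Conditions: DDQ, CH2Cl2/pH 7 buffer (10:1), 0 °C
Reagents that add atoms: none
Why: Oxidative PMB ether cleavage, in which DDQ abstracts hydride from the electron-rich 4-methoxybenzylic position and water hydrolyses the oxocarbenium ion, while the ester-bearing benzylic positions of the substrate are deactivated toward this oxidation.

Step 12
Reactants: 18 the allylic alcohol from step 11
Product: 19 (R)-1-[(2R,3S)-3-acetoxy-2-(3-oxoprop-1-en-2-yl)-2,3-dihydrobenzofuran-5-yl]ethyl (Z)-2-methylbut-2-enoate
Conditions: MnO2 (activated, excess), CH2Cl2, rt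
Reagents that add atoms: none
Why: Chemoselective MnO2 oxidation of the primary allylic alcohol to the 2-substituted propenal on a neutral surface oxidant, which leaves both esters and the C2 and C3 centres unaffected.

**Compound list**

1 | 2-bromoprop-2-en-1-ol | C=C(Br)CO | starting material
2 | 2-bromo-3-(4-methoxybenzyloxy)prop-1-ene | C=C(Br)COCc1ccc(OC)cc1 | intermediate
3 | (S)-2,2-dimethyl-1,3-dioxolane-4-carbaldehyde | O=C[C@@H]1COC(C)(C)O1 | starting material
4 | [3-(4-methoxybenzyloxy)prop-1-en-2-yl]lithium (2-lithioallyl PMB ether) | [Li]C(=C)COCc1ccc(OC)cc1 | intermediate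
5 | (R)-1-[(S)-2,2-dimethyl-1,3-dioxolan-4-yl]-2-[(4-methoxybenzyloxy)methyl]prop-2-en-1-ol (anti adduct) | C=C(COCc1ccc(OC)cc1)[C@@H](O)[C@@H]1COC(C)(C)O1 | intermediate
6 | 4'-fluoroacetophenone | CC(=O)c1ccc(F)cc1 | starting material
7 | 4'-fluoro-3'-iodoacetophenone | CC(=O)c1ccc(F)c(I)c1 | intermediate
8 | 1-[4-({(R)-1-[(S)-2,2-dimethyl-1,3-dioxolan-4-yl]-2-[(4-methoxybenzyloxy)methyl]prop-2-en-1-yl}oxy)-3-iodophenyl]ethan-1-one | C=C(COCc1ccc(OC)cc1)[C@@H](Oc1ccc(C(C)=O)cc1I)[C@@H]1COC(C)(C)O1 | intermediate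
9 | 1-[4-({(2S,3R)-1,2-dihydroxy-4-[(4-methoxybenzyloxy)methyl]pent-4-en-3-yl}oxy)-3-iodophenyl]ethan-1-one | C=C(COCc1ccc(OC)cc1)[C@@H](Oc1ccc(C(C)=O)cc1I)[C@@H](O)CO | intermediate
10 | (R)-2-(4-acetyl-2-iodophenoxy)-3-[(4-methoxybenzyloxy)methyl]but-3-enal | C=C(COCc1ccc(OC)cc1)[C@H](C=O)Oc1ccc(C(C)=O)cc1I | intermediate
11 | arylchromium dichloride derived from 10 (CrCl2 group in place of iodine) | C=C(COCc1ccc(OC)cc1)[C@H](C=O)Oc1ccc(C(C)=O)cc1[Cr](Cl)Cl | intermediate
12 | 1-{(2R,3S)-3-hydroxy-2-[3-(4-methoxybenzyloxy)prop-1-en-2-yl]-2,3-dihydrobenzofuran-5-yl}ethan-1-one (trans) | C=C(COCc1ccc(OC)cc1)[C@H]1Oc2ccc(C(C)=O)cc2[C@@H]1O | intermediate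
13 | (2R,3S)-5-acetyl-2-[3-(4-methoxybenzyloxy)prop-1-en-2-yl]-2,3-dihydrobenzofuran-3-yl acetate | C=C(COCc1ccc(OC)cc1)[C@H]1Oc2ccc(C(C)=O)cc2[C@@H]1OC(C)=O | intermediate
14 | (2R,3S)-5-[(R)-1-hydroxyethyl]-2-[3-(4-methoxybenzyloxy)prop-1-en-2-yl]-2,3-dihydrobenzofuran-3-yl acetate | C=C(COCc1ccc(OC)cc1)[C@H]1Oc2ccc([C@@H](C)O)cc2[C@@H]1OC(C)=O | intermediate
15 | angelic acid, (Z)-2-methylbut-2-enoic acid | C/C=C(/C)C(=O)O | starting material
16 | (Z)-2-methylbut-2-enoic 2,4,6-trichlorobenzoic anhydride | C/C=C(/C)C(=O)OC(=O)c1c(Cl)cc(Cl)cc1Cl | intermediate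
17 | (R)-1-{(2R,3S)-3-acetoxy-2-[3-(4-methoxybenzyloxy)prop-1-en-2-yl]-2,3-dihydrobenzofuran-5-yl}ethyl (Z)-2-methylbut-2-enoate | C=C(COCc1ccc(OC)cc1)[C@H]1Oc2ccc([C@@H](C)OC(=O)/C(C)=C\C)cc2[C@@H]1OC(C)=O | intermediate
18 | (R)-1-[(2R,3S)-3-acetoxy-2-(3-hydroxyprop-1-en-2-yl)-2,3-dihydrobenzofuran-5-yl]ethyl (Z)-2-methylbut-2-enoate | C=C(CO)[C@H]1Oc2ccc([C@@H](C)OC(=O)/C(C)=C\C)cc2[C@@H]1OC(C)=O | intermediate
19 | (R)-1-[(2R,3S)-3-acetoxy-2-(3-oxoprop-1-en-2-yl)-2,3-dihydrobenzofuran-5-yl]ethyl (Z)-2-methylbut-2-enoate | C=C(C=O)[C@H]1Oc2ccc([C@@H](C)OC(=O)/C(C)=C\C)cc2[C@@H]1OC(C)=O | target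

**Step count and risks**

Total steps: 12. Longest linear sequence: 11 steps (steps 1, 2 and 4 to 12; step 3 is a one-step branch).

Steps most likely to fail:

1. Step 7: poor facial selectivity in the addition of the arylchromium to the aldehyde, so that the cis carbinol dominates, with insertion of the arylnickel into the neighbouring alkene as a second drain. The fallback sets the C3 centre by SN2 inversion instead of by face control. It sets out from aldehyde 10, whose closure would then give mainly 1-{(2R,3R)-3-hydroxy-2-[3-(4-methoxybenzyloxy)prop-1-en-2-yl]-2,3-dihydrobenzofuran-5-yl}ethan-1-one F1. Treating this cis carbinol with acetic acid, PPh3 and diisopropyl azodicarboxylate in toluene at 0 °C (Mitsunobu reaction) should give the trans acetate directly, and the route is rejoined at 13.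

2. Step 2: low Felkin facial selectivity in the addition of the vinyllithium, which would leave much of the material as the syn epimer. The fallback sets out from 2 and 3 and recovers that material by stereospecific inversion. The co-formed (S)-1-[(S)-2,2-dimethyl-1,3-dioxolan-4-yl]-2-[(4-methoxybenzyloxy)methyl]prop-2-en-1-ol F2 is converted with 4-nitrobenzoic acid, PPh3 and diisopropyl azodicarboxylate in THF into the inverted ester (R)-1-[(S)-2,2-dimethyl-1,3-dioxolan-4-yl]-2-[(4-methoxybenzyloxy)methyl]prop-2-en-1-yl 4-nitrobenzoate F3. Methanolysis with K2CO3 in MeOH then returns to 5.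

3. Step 4: slow substitution by the hindered secondary alkoxide, with competing enolisation and aldol condensation of the methyl ketone. The fallback sets out from 5 and uses commercial 4-fluoro-3-iodobenzaldehyde (O=Cc1ccc(F)c(I)c1), whose activating group is stronger and cannot enolise. Under the same base it should give 4-({(R)-1-[(S)-2,2-dimethyl-1,3-dioxolan-4-yl]-2-[(4-methoxybenzyloxy)methyl]prop-2-en-1-yl}oxy)-3-iodobenzaldehyde F4. Addition of MeMgBr in THF at −78 °C gives the carbinol 1-[4-({(R)-1-[(S)-2,2-dimethyl-1,3-dioxolan-4-yl]-2-[(4-methoxybenzyloxy)methyl]prop-2-en-1-yl}oxy)-3-iodophenyl]ethan-1-ol F5 as a mixture of epimers at the new centre. Dess–Martin oxidation in CH2Cl2 then returns to ketone 8.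

Further compounds
F1 | step 7 | 1-{(2R,3R)-3-hydroxy-2-[3-(4-methoxybenzyloxy)prop-1-en-2-yl]-2,3-dihydrobenzofuran-5-yl}ethan-1-one (cis) | C=C(COCc1ccc(OC)cc1)[C@H]1Oc2ccc(C(C)=O)cc2[C@H]1O
F2 | step 2 | (S)-1-[(S)-2,2-dimethyl-1,3-dioxolan-4-yl]-2-[(4-methoxybenzyloxy)methyl]prop-2-en-1-ol (syn epimer) | C=C(COCc1ccc(OC)cc1)[C@H](O)[C@@H]1COC(C)(C)O1
F3 | step 2 | (R)-1-[(S)-2,2-dimethyl-1,3-dioxolan-4-yl]-2-[(4-methoxybenzyloxy)methyl]prop-2-en-1-yl 4-nitrobenzoate | C=C(COCc1ccc(OC)cc1)[C@@H](OC(=O)c1ccc(cc1)[N+](=O)[O-])[C@@H]1COC(C)(C)O1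
F4 | step 4 | 4-({(R)-1-[(S)-2,2-dimethyl-1,3-dioxolan-4-yl]-2-[(4-methoxybenzyloxy)methyl]prop-2-en-1-yl}oxy)-3-iodobenzaldehyde | C=C(COCc1ccc(OC)cc1)[C@@H](Oc1ccc(C=O)cc1I)[C@@H]1COC(C)(C)O1
F5 | step 4 | 1-[4-({(R)-1-[(S)-2,2-dimethyl-1,3-dioxolan-4-yl]-2-[(4-methoxybenzyloxy)methyl]prop-2-en-1-yl}oxy)-3-iodophenyl]ethan-1-ol (epimer mixture at the new carbinol) | C=C(COCc1ccc(OC)cc1)[C@@H](Oc1ccc(C(C)O)cc1I)[C@@H]1COC(C)(C)O1
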